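**Assumptions (one line each)**
- The given SMILES is the natural (−)-enantiomer. By CIP analysis of the SMILES, the quaternary aminal carbon is R and the CH aminal carbon is S.
- The cis-fused tetracycle is the only feasible ring-fusion diastereomer, so only the absolute configuration needs to be established.

**Retrosynthetic overview**
1. The target comes from (±)-dibromophakellstatin by resolution on a chiral stationary phase (CSP-HPLC).
2. The two adjacent N,N-aminal carbons (quaternary C and CH) are the oxidation level of an α-ketoaldehyde condensed with urea. The two tethered N–H groups (amide N–H and pyrrole N–H) close the remaining rings.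
3. Ring-forming order, in one acid-mediated cascade: imidazolidinone (urea plus aldehyde), then pyrrolidine (amide N onto the ketone-derived N-acyliminium), then pyrrolo-piperazinone (pyrrole N onto the aldehyde-derived N-acyliminium).
4. The ketoaldehyde comes from a terminal alkene by dihydroxylation and diol oxidation. The alkene amide comes from 4,5-dibromopyrrole-2-carboxylic acid and pent-4-en-1-amine.

---

**Step 1**
Reactants: 1 (4,5-dibromo-1H-pyrrole-2-carboxylic acid) and 2 (pent-4-en-1-amine)
Product: 3 (4,5-dibromo-N-(pent-4-en-1-yl)-1H-pyrrole-2-carboxamide)
Conditions: EDC·HCl, HOBt, DIPEA, DMF, 0 °C → rt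
Reagents that add atoms: none
Why: This is a standard carbodiimide amide coupling, and the free pyrrole N–H and the C–Br bonds are untouched. No stereocenter is involved.

**Step 2**
Reactants: 3
Product: 4 (4,5-dibromo-N-(4,5-dihydroxypentyl)-1H-pyrrole-2-carboxamide, racemic at C4)
Conditions: K2OsO4·2H2O (2 mol %), NMO, acetone/H2O 4:1, rt
Reagents that add atoms: N-methylmorpholine N-oxide, C[N+]1([O-])CCOCC1 (oxygen source); water, O (hydrolyses the osmate ester)
Why: Upjohn syn-dihydroxylation reacts at the isolated terminal alkene, while the electron-poor dibromopyrrole is inert. The new carbinol stereocenter is racemic and is destroyed in step 3.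

**Step 3**
Reactants: 4
Product: 5 (4,5-dibromo-N-(4,5-dioxopentyl)-1H-pyrrole-2-carboxamide, isolated as its hydrate)
Conditions: IBX (3 equiv), EtOAc, 80 °C; filter off the iodine by-products and concentrate. Use the crude product immediately.
Reagents that add atoms: none
Why: IBX oxidises a vicinal diol to the α-ketoaldehyde (secondary OH to ketone, primary OH to aldehyde) without C–C cleavage, unlike periodate or Pb(IV). The pyrrole N–H, amide and C–Br groups survive.

**Step 4**
Reactants: 5 and 6 (urea)
Product: 7 ((±)-dibromophakellstatin)
Conditions: urea (5–10 equiv), p-TsOH·H2O (0.3 equiv), MeCN, 4 Å MS, 60 °C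
Reagents that add atoms: none (urea is the reactant, and the catalyst leaves no atoms)
Why: This is an acid-catalysed urea/1,2-dicarbonyl condensation of the glycoluril/Biltz type, followed by two intramolecular amidoalkylation (N-acyliminium) cyclisations. The amide N–H closes the pyrrolidine at the ketone-derived carbon, and the pyrrole N–H closes the six-membered lactam at the aldehyde-derived carbon. The fused 5/5/6 framework forces the two aminal stereocentres to be cis, so the cascade gives the natural relative configuration as a racemate under thermodynamic control. Overall this is 5 + urea − 2 H2O (C11H10Br2N4O2).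

**Step 5**
Reactants: 7
Product: 8 ((−)-dibromophakellstatin, the target)
Conditions: preparative HPLC, Chiralpak IC (or IA), n-hexane/EtOH, rt; collect the (−) enantiomer
Reagents that add atoms: none
Why: Resolution sets the absolute configuration (quaternary C = R, CH = S). Both stereocentres are locked in fused aminal rings, so they cannot epimerise or racemise afterwards.

---

**Compound list**
1 | 4,5-Dibromo-1H-pyrrole-2-carboxylic acid | OC(=O)c1cc(Br)c(Br)[nH]1 | starting material
2 | Pent-4-en-1-amine | C=CCCCN | starting material
3 | 4,5-Dibromo-N-(pent-4-en-1-yl)-1H-pyrrole-2-carboxamide | C=CCCCNC(=O)c1cc(Br)c(Br)[nH]1 | intermediate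
4 | 4,5-Dibromo-N-(4,5-dihydroxypentyl)-1H-pyrrole-2-carboxamide (racemic at C4) | OCC(O)CCCNC(=O)c1cc(Br)c(Br)[nH]1 | intermediate
5 | 4,5-Dibromo-N-(4,5-dioxopentyl)-1H-pyrrole-2-carboxamide (hydrate) | O=CC(=O)CCCNC(=O)c1cc(Br)c(Br)[nH]1 | intermediate
6 | Urea | NC(N)=O | starting material
7 | (±)-Dibromophakellstatin (racemate; SMILES shows the relative configuration) | O=C1N[C@H]2n3c(cc(Br)c3Br)C(=O)N3CCC[C@]23N1 | intermediate
8 | (−)-Dibromophakellstatin | O=C1N[C@H]2n3c(cc(Br)c3Br)C(=O)N3CCC[C@]23N1 | target

**Totals**
- Total steps: 5 (4 chemical steps plus 1 resolution).
- Longest linear sequence: 5 steps (1 → 3 → 4 → 5 → 7 → 8).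

**Three steps most likely to fail**
1. **Step 4 (cascade).** The α-ketoaldehyde and urea could instead give hydantoin rearrangement or glycoluril-type oligomers, and the weakly nucleophilic pyrrole N–H may not close the last ring.
   Fallback: take a different approach through the achiral tricyclic pyrrolo-pyrazinone enamide. Acylate 2-methyl-1-pyrroline with 4,5-dibromopyrrole-2-carbonyl chloride, and use NBS/base to close the piperazinone by pyrrole N-alkylation. Then diaminate the enamide C=C with NBS and a urea N-nucleophile, closing the imidazolidinone by intramolecular displacement.
2. **Step 3 (IBX oxidation).** The glyoxal hydrate may be unstable, and diol cleavage or over-oxidation is possible.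
   Fallback: make the ketoaldehyde from γ-aminobutyric acid instead. Couple the pyrrole acid to GABA, convert the acid to the diazoketone (mixed anhydride, then TMSCHN2), and oxidise it with dimethyldioxirane to the α-ketoaldehyde.
3. **Step 5 (resolution).** Separation on the chiral stationary phase may be poor, and throughput is limited to at most 50%.
   Fallback: make the route enantioselective. Run the step 4 cascade with an enantiopure N-(1-arylethyl)urea as a removable auxiliary. Separate the diastereomers on silica, then remove the auxiliary with TFA. A chiral phosphoric acid as the cascade catalyst is the alternative.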